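**Retrosynthetic overview**

1. The strategy rests on one feature: rings B and C are propionylphloroglucinol rings made non-aromatic only by the two methyl groups on one sp3 carbon, C(CH3)2, which lies between the two enolic C–OH carbons. In the aromatic form that carbon is the only ring carbon bearing hydrogen, whereas ring A (the butyryl ring) has no free carbon.
2. Key disconnection: the four C–CH3 bonds (two on ring B, two on ring C) are cut to give the fully aromatic trimer 13 and four MeI, a two-directional dearomatising C-methylation.
3. Trimer 13 is cut at its two ArCH2–Ar bonds to the bis-Mannich base 9 of butyrylphloroglucinol (a double ortho-quinone methide donor) and two molecules of propionylphloroglucinol 5.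
4. Compound 9 comes from butyrylphloroglucinol 3, formaldehyde and dimethylamine; 3 and 5 come from phloroglucinol by Friedel–Crafts acylation.
5. No ring is formed: all three carbocycles come from phloroglucinol. Ring A is functionalised first, rings B and C are attached next and dearomatised last.

Key step: step 5

Assumption: the target is written as one of several rapidly interconverting enol tautomers of rings B and C, so no tautomer control is planned. The four methylations of step 5 are taken to arrive in statistical order, and compounds 15 to 18 are the partly methylated species on the way (16 and 17 are parallel, not consecutive).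

**Route**

Step 1
Reactants: 1 phloroglucinol; 2 butyryl chloride
Product: 3 butyrylphloroglucinol, 1-(2,4,6-trihydroxyphenyl)butan-1-one
Conditions: AlCl3 (4 equiv), PhNO2, 2 (1.05 equiv), 0 °C → 65 °C; then ice, 2 M HCl
Reagents that add atoms: butyryl chloride (2), CCCC(Cl)=O
Why: Friedel–Crafts C-acylation of a very electron-rich arene, in which the first acyl group chelates aluminium and deactivates the ring so that monoacylation should dominate, and any aryl ester formed first should pass to the same ketone by Fries rearrangement.

Step 2
Reactants: 1 phloroglucinol; 4 propionyl chloride
Product: 5 propionylphloroglucinol, 1-(2,4,6-trihydroxyphenyl)propan-1-one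
Conditions: AlCl3 (4 equiv), PhNO2, 4 (1.05 equiv), 0 °C → 65 °C; then ice, 2 M HCl
Reagents that add atoms: propionyl chloride (4), CCC(Cl)=O
Why: The same Friedel–Crafts monoacylation as in step 1, self-limiting for the same reason.

Step 3
Reactants: 3 butyrylphloroglucinol; 6 formaldehyde; 7 dimethylamine
Product: 9 bis-Mannich base 1-[3,5-bis(dimethylaminomethyl)-2,4,6-trihydroxyphenyl]butan-1-one, via mono-Mannich base 8 (not isolated)
Conditions: 37% aq CH2O (2.4 equiv) and 40% aq Me2NH (2.4 equiv) premixed at 0 °C, EtOH, 0 °C → rt; zwitterionic 9 collected by filtration or evaporation
Reagents that add atoms: formaldehyde (6), C=O; dimethylamine (7), CNC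
Why: Double phenolic Mannich reaction, in which the iminium ion released from the premixed aminol attacks the two free ring carbons of 3, each flanked by two hydroxyl-bearing carbons, and once both are substituted 9 has no ring C–H left with which to alkylate itself.

Step 4
Reactants: 9 bis-Mannich base; 5 propionylphloroglucinol (8 equiv, excess recovered)
Product: 13 aromatic trimer 1-[2,4,6-trihydroxy-3,5-bis(2,4,6-trihydroxy-3-propanoylbenzyl)phenyl]butan-1-one, via ortho-quinone methide 10 (not isolated), via mono-bridged Mannich base 11 (not isolated), via ortho-quinone methide 12 (not isolated)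
Conditions: 5 (8 equiv), 1,4-dioxane, 90 °C, argon sweep, slow addition of 9 in a little DMF; chromatography
Reagents that add atoms: propionylphloroglucinol (5), CCC(=O)c1c(O)cc(O)cc1O
Why: Each zwitterionic phenolic Mannich arm loses dimethylamine on heating to give an ortho-quinone methide, which is trapped by Michael-type (Friedel–Crafts) addition of a free ring carbon of 5 followed by rearomatisation, a known way to build diarylmethane bridges between phloroglucinols; the large excess of 5 and the slow addition of 9 should keep a second quinone methide from reaching the remaining free carbon of a ring already attached.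

Step 5
Reactants: 13 aromatic trimer; 14 iodomethane
Product: 19 target CNP0212485.0, via mono-C-methyl trimer 15 (not isolated), via bis(C-methyl) trimer 16 (not isolated), via gem-dimethyl mono-dienone trimer 17 (not isolated), via tri-C-methyl trimer 18 (not isolated)
Conditions: NaOMe (8 equiv), degassed MeOH, argon, 0 °C; MeI (4.2 equiv, in portions), 0 °C → rt; then cold 1 M HCl to pH 2
Reagents that add atoms: iodomethane (14), CI
Why: In methanolic NaOMe each outer ring is a polyanion whose most acidic oxygen (para to the propionyl group) is conjugated to the single ring C–H, and this carbon attacks MeI by SN2 as a vinylogous enolate; the monomethylated ring re-aromatises by tautomerisation, is deprotonated again, and a second SN2 at the same carbon makes it the quaternary C(CH3)2 and leaves the ring as the propionyl-chelated cyclohexadienone. The closest known reaction type is the NaOMe/MeI gem-C-dimethylation of acylphloroglucinols to acylfilicinic acids, run here in two directions on one molecule. No ring is closed and no stereocentre arises, since each new quaternary carbon carries two identical methyl groups. The step needs carbon over oxygen selectivity and free carbon over bridge-bearing carbon selectivity: the protic medium hydrogen-bonds the phenoxide oxygens and favours C-alkylation by the soft electrophile, the free carbon is the least hindered nucleophilic site of each outer ring and its first methylation restores aromaticity, whereas every other ring carbon of rings A, B and C would have to become a crowded quaternary centre next to a CH2 bridge or an acyl group. Holding MeI close to four equivalents, low temperature and exclusion of oxygen should limit over-methylation, retro-Michael exchange of the methylene bridges and phenolate oxidation, and the partly methylated compounds 15 to 18 all converge on 19 whichever ring reacts first.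

**Compound list**

1 | phloroglucinol (benzene-1,3,5-triol) | Oc1cc(O)cc(O)c1 | starting material
2 | butyryl chloride | CCCC(Cl)=O | starting material
3 | butyrylphloroglucinol, 1-(2,4,6-trihydroxyphenyl)butan-1-one | CCCC(=O)c1c(O)cc(O)cc1O | intermediate
4 | propionyl chloride | CCC(Cl)=O | starting material
5 | propionylphloroglucinol, 1-(2,4,6-trihydroxyphenyl)propan-1-one | CCC(=O)c1c(O)cc(O)cc1O | intermediate
6 | formaldehyde | C=O | starting material
7 | dimethylamine | CNC | starting material
8 | mono-Mannich base, 1-[3-(dimethylaminomethyl)-2,4,6-trihydroxyphenyl]butan-1-one (not isolated) | CCCC(=O)c1c(O)cc(O)c(CN(C)C)c1O | intermediate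
9 | bis-Mannich base, 1-[3,5-bis(dimethylaminomethyl)-2,4,6-trihydroxyphenyl]butan-1-one | CCCC(=O)c1c(O)c(CN(C)C)c(O)c(CN(C)C)c1O | intermediate
10 | ortho-quinone methide of ring A still carrying one dimethylaminomethyl arm (not isolated) | CCCC(=O)C1=C(O)C(CN(C)C)=C(O)C(=C)C1=O | intermediate
11 | mono-bridged Mannich base: ring A with one 2,4,6-trihydroxy-3-propanoylbenzyl group and one dimethylaminomethyl arm (not isolated) | CCCC(=O)c1c(O)c(CN(C)C)c(O)c(Cc2c(O)cc(O)c(C(=O)CC)c2O)c1O | intermediate
12 | ortho-quinone methide of ring A carrying one 2,4,6-trihydroxy-3-propanoylbenzyl group (not isolated) | CCCC(=O)C1=C(O)C(Cc2c(O)cc(O)c(C(=O)CC)c2O)=C(O)C(=C)C1=O | intermediate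
13 | aromatic trimer, 1-[2,4,6-trihydroxy-3,5-bis(2,4,6-trihydroxy-3-propanoylbenzyl)phenyl]butan-1-one | CCCC(=O)c1c(O)c(Cc2c(O)cc(O)c(C(=O)CC)c2O)c(O)c(Cc2c(O)cc(O)c(C(=O)CC)c2O)c1O | intermediate
14 | iodomethane | CI | starting material
15 | mono-C-methyl trimer: one outer ring methylated once at its free carbon (not isolated) | CCCC(=O)c1c(O)c(Cc2c(O)c(C)c(O)c(C(=O)CC)c2O)c(O)c(Cc2c(O)cc(O)c(C(=O)CC)c2O)c1O | intermediate
16 | bis(C-methyl) trimer: each outer ring methylated once, all rings aromatic (not isolated) | CCCC(=O)c1c(O)c(Cc2c(O)c(C)c(O)c(C(=O)CC)c2O)c(O)c(Cc2c(O)c(C)c(O)c(C(=O)CC)c2O)c1O | intermediate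
17 | gem-dimethyl mono-dienone trimer: one outer ring as the 4,4-dimethyl dienone, the other unmethylated (not isolated) | CCCC(=O)c1c(O)c(CC2=C(O)C(C)(C)C(O)=C(C(=O)CC)C2=O)c(O)c(Cc2c(O)cc(O)c(C(=O)CC)c2O)c1O | intermediate
18 | tri-C-methyl trimer: one outer ring as the 4,4-dimethyl dienone, the other monomethylated and aromatic (not isolated) | CCCC(=O)c1c(O)c(CC2=C(O)C(C)(C)C(O)=C(C(=O)CC)C2=O)c(O)c(Cc2c(O)c(C)c(O)c(C(=O)CC)c2O)c1O | intermediate
19 | CNP0212485.0, 2,2'-[(5-butanoyl-2,4,6-trihydroxy-1,3-phenylene)bis(methylene)]bis(3,5-dihydroxy-4,4-dimethyl-6-propanoylcyclohexa-2,5-dien-1-one) | CCCC(=O)c1c(O)c(CC2=C(O)C(C)(C)C(O)=C(C(=O)CC)C2=O)c(O)c(CC2=C(O)C(C)(C)C(O)=C(C(=O)CC)C2=O)c1O | target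

**Step count**

Total steps: 5. Longest linear sequence: 4 steps (steps 1, 3, 4 and 5, from phloroglucinol); step 2 is a one-step side branch.

**Steps most likely to fail, with fallbacks**

Step 5 (most at risk). The fourfold methylation may lose site selectivity through O-methylation, attack at the bridge-bearing carbons of rings A, B or C, or uneven delivery of methyl groups to rings B and C. The methylene bridges may also exchange in base by retro-Michael cleavage and recombination. The fallback installs the gem-dimethyl groups before the bridges are made; it sets out from 5 and 9 and comes back to the route at 19. Compound 5 would be C-methylated on its own with NaOMe and MeI in MeOH, the established acylfilicinic acid preparation, and 2-propanoyl-3,5-dihydroxy-4,4-dimethylcyclohexa-2,5-dien-1-one (propionylfilicinic acid) F1 would be separated from its isomers at the monomer stage. F1 has a single nucleophilic ring carbon, so heating 2.5 equivalents with 9 in dioxane at 90 °C should trap both ortho-quinone methides without oligomerisation and give 19 directly.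

Step 4. Bridging may run on: a ring of 5 already attached keeps one free nucleophilic carbon and can capture a second quinone methide, leading to oligomers, with the excess of 5 as the only control. The fallback uses a nucleophile with only one free carbon; it sets out from 4 and 9 and comes back to the route at 16. Purchased 2-methylbenzene-1,3,5-triol (2-methylphloroglucinol) F2 would be acylated with 4 under the AlCl3 conditions of step 2. Its two free carbons are equivalent, so a single ketone, 1-(2,4,6-trihydroxy-3-methylphenyl)propan-1-one F3, is expected. Heating F3 (2.4 equiv) with 9 as in step 4 should give 16, which is then taken through step 5 with about two equivalents of MeI, so the dearomatising methylation stays as the closing event.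

Step 3. The mono-Mannich base 8 may eliminate amine early and alkylate unreacted 3, giving methylene-bridged homo-oligomers, or the second aminomethylation may stall and 9 may shed amine on isolation. The fallback reverses the polarity of the bridge formation; it sets out from 3 (with 6 and 7) and comes back to the route at 16. 1-(2,4,6-Trihydroxy-3-methylphenyl)propan-1-one F3, made from F2 and 4 as in the fallback to step 4, would be aminomethylated at its only free ring carbon with premixed 6 and 7 to give 1-[3-(dimethylaminomethyl)-2,4,6-trihydroxy-5-methylphenyl]propan-1-one F4, which has no ring C–H and cannot alkylate itself at carbon. Heating F4 (2.2 equiv) with 3 in dioxane at 90 °C should alkylate exactly the two free carbons of 3 and give 16, which rejoins step 5 with about two equivalents of MeI.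

**Further compounds**

F1 | step 5 | propionylfilicinic acid, 2-propanoyl-3,5-dihydroxy-4,4-dimethylcyclohexa-2,5-dien-1-one | CCC(=O)C1=C(O)C(C)(C)C(O)=CC1=O
F2 | step 4 | 2-methylphloroglucinol, 2-methylbenzene-1,3,5-triol (purchased) | Cc1c(O)cc(O)cc1O
F3 | step 4 | 1-(2,4,6-trihydroxy-3-methylphenyl)propan-1-one | CCC(=O)c1c(O)cc(O)c(C)c1O
F4 | step 3 | 1-[3-(dimethylaminomethyl)-2,4,6-trihydroxy-5-methylphenyl]propan-1-one | CCC(=O)c1c(O)c(C)c(O)c(CN(C)C)c1O
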